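The oxocene (O, C7–C13; numbering from the alkyne terminus C1) is read as a six-membered dihydropyranone ring (O, C7, C8, C9, C10, C13) into whose C10–C13 bond the two-carbon unit C11–C12 has been inserted. The key step, a head-to-tail enone–alkene [2+2] photocycloaddition, lays 1,1-diethoxyethene across the C10=C13 enol-ether double bond of a 6-ethyl-2,3-dihydro-4H-pyran-4-one. This makes C10–C11 and C12–C13 at once, with C12 as a masked ketone. It exploits the vinylic C10/ether-bearing C13 pair flanking the CH2–CHBr segment. Radical scission of the shared C10–C13 bond then expands the 2-oxabicyclo[4.2.0]octane to the Z-oxocene and erases every photochemical stereocentre.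

Key step: step 3

Remark on numbering: atoms carry the numbers C1 (alkyne CH) to C15 (ethyl CH3). The ring oxygen bridges C7 and C13, OAc sits on C6 and Br on C12.
Assumption: (S)-glyceraldehyde acetonide 2 is taken as purchasable. It is otherwise one oxidation away from commercial (R)-solketal.
Remark: the SMILES of 7, 8 and 9 show the expected major isomer. The facial isomer and the C9 epimer give the same product in step 6.

Step 1
Reactants: 1 hex-3-yn-2-one; 2 (S)-glyceraldehyde acetonide
Product: 4 (1R)-1-[(4S)-2,2-dimethyl-1,3-dioxolan-4-yl]-1-hydroxyhept-4-yn-3-one, via lithium enolate 3 (not isolated)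
Conditions: LDA, THF, −78 °C; then 2, −78 °C; aq NH4Cl quench at −78 °C
Reagents that add atoms: none
Why: Kinetic deprotonation of the methyl ketone and aldol addition of the lithium enolate to the α-alkoxy aldehyde should follow the polar Felkin–Anh model (attack anti to the C6–O bond), which sets C7 as R and anti to the C6 oxygen, the minor syn isomer being removable by chromatography.

Step 2
Reactants: 4 β-hydroxy ynone
Product: 5 (2R)-2-[(4S)-2,2-dimethyl-1,3-dioxolan-4-yl]-6-ethyl-2,3-dihydro-4H-pyran-4-one
Conditions: Ph3PAuCl (5 mol %), AgOTf (5 mol %), 4 Å MS, CH2Cl2, rt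
Reagents that add atoms: none
Why: Carbophilic activation of the ynone by the cationic gold complex should trigger a 6-endo-dig oxa-Michael cycloisomerisation of the C7 hydroxyl onto the β-alkynyl carbon C13, a known entry to 2,3-dihydro-4H-pyran-4-ones that touches neither C6 nor C7.

Step 3
Reactants: 5 dihydropyranone; 6 1,1-diethoxyethene (ketene diethyl acetal, large excess)
Product: 7 (1R,3R,6R)-3-[(4S)-2,2-dimethyl-1,3-dioxolan-4-yl]-8,8-diethoxy-1-ethyl-2-oxabicyclo[4.2.0]octan-5-one (cis-fused, cyclobutane anti to the dioxolanyl group)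
Conditions: hν (about 300 nm, Pyrex), 6 (15 equiv), MeCN, 0 °C, Ar; filtration through basic Al2O3
Reagents that add atoms: none
Why: Direct excitation and intersystem crossing give the triplet of the vinylogous ester 5, whose unsubstituted α-carbon C10 bonds first to the CH2 terminus of the electron-rich alkene, so that the triplet 1,4-biradical carries its spins on C13 (tertiary and α-oxygenated) and on the diethoxy carbon C12, and spin inversion followed by radical recombination closes C12–C13. The closest known reaction type is the head-to-tail enone–alkene [2+2] photocycloaddition of cyclohexenones, 3(2H)-furanones and 2,3-dihydro-4H-pyran-4-ones with 1,1-dialkoxyethenes, the first half of a de Mayo sequence. One ring is closed, the cyclobutane C10–C11–C12–C13, by intermolecular two-bond annulation onto the C10=C13 bond with a 1,4-biradical recombination as the last event; strain favours the cis fusion of the four- and six-membered rings, and any trans-fused adduct is epimerised at the enolisable C10 on basic Al2O3. The new stereocentres C10 and C13 are set by approach of the alkene anti to the C7 dioxolanyl group, but neither needs control, because C10 becomes sp2 and C13 a planar radical in step 6 and C12 is not stereogenic, so that all facial and fusion isomers converge. The selectivity that is needed is regiochemical (CH2 to C10, acetal carbon to C13), and it is secured by the fully substituted, hindered C13, by the stability of the C13/C12 biradical and by the donor character of the alkene; a biradical that fails to close only reverts to 5 and 6. The C9 carbonyl serves twice, as the chromophore here and as the radical trigger of the ring expansion, while the excess of alkene suppresses dimerisation of 5.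

Step 4
Reactants: 7 photoadduct
Product: 8 (1R,3R,5S,6S)-3-[(4S)-2,2-dimethyl-1,3-dioxolan-4-yl]-8,8-diethoxy-1-ethyl-2-oxabicyclo[4.2.0]octan-5-ol (hydroxyl cis to the cyclobutane)
Conditions: NaBH4, MeOH, 0 °C
Reagents that add atoms: none
Why: Borohydride 1,2-reduction of the six-ring ketone should occur from the face away from the adjacent cyclobutane carbon C11 and leaves both ketals intact, and the C9 configuration is of no consequence since C9 becomes a planar radical in step 6.

Step 5
Reactants: 8 alcohol
Product: 9 O-[(1R,3R,5S,6S)-3-[(4S)-2,2-dimethyl-1,3-dioxolan-4-yl]-8,8-diethoxy-1-ethyl-2-oxabicyclo[4.2.0]octan-5-yl] 1H-imidazole-1-carbothioate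
Conditions: 1,1'-thiocarbonyldiimidazole, DMAP (cat), ClCH2CH2Cl, 70 °C
Reagents that add atoms: 1,1'-thiocarbonyldiimidazole, S=C(n1ccnc1)n1ccnc1
Why: Thioacylation of the secondary alcohol under neutral conditions gives the radical precursor of a Barton–McCombie deoxygenation without touching the acid-labile ketals.

Step 6
Reactants: 9 imidazolylthiocarbonate
Product: 10 (2R,5Z,8R)-8-[(4S)-2,2-dimethyl-1,3-dioxolan-4-yl]-3,3-diethoxy-2-ethyl-3,4,7,8-tetrahydro-2H-oxocine
Conditions: Bu3SnH, AIBN, PhH (0.02 M), 80 °C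
Reagents that add atoms: none
Why: Barton–McCombie generation of the C9 radical starts a cyclobutylcarbinyl radical β-scission (known for thiocarbonyl derivatives of enone photoadducts) that should cleave the shared C10–C13 bond, because this releases the cyclobutane strain and gives a tertiary oxygen-stabilised C13 radical instead of a primary C11 radical, only the Z C9=C10 alkene being attainable in the eight-membered ring, and the tin hydride then delivers hydrogen to C13 along the pseudo-axial lobe so that the ethyl group and the C7 substituent both end pseudo-equatorial, that is cis (13R).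

Step 7
Reactants: 10 oxocene ketal
Product: 11 (2R,5Z,8R)-8-[(4S)-2,2-dimethyl-1,3-dioxolan-4-yl]-2-ethyl-7,8-dihydro-2H-oxocin-3(4H)-one
Conditions: p-TsOH·H2O (cat), wet acetone, rt, short contact
Reagents that add atoms: water, O
Why: Acid-catalysed hydrolysis of the acyclic diethyl ketal is faster than that of the dioxolane, which is further held in place by the acetone medium, and brief mild acid should leave the β,γ-alkene and the C13 centre unchanged.

Step 8
Reactants: 11 oxocenone
Product: 12 (2R,3R,5Z,8R)-8-[(4S)-2,2-dimethyl-1,3-dioxolan-4-yl]-2-ethyl-3,4,7,8-tetrahydro-2H-oxocin-3-ol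
Conditions: LiBH(s-Bu)3 (L-Selectride), THF, −78 °C; H2O quench
Reagents that add atoms: none
Why: The bulky non-chelating borohydride should attack the C12 carbonyl from the ring periphery in the polar Felkin–Anh sense, anti to the C13–O bond and past the C13 hydrogen, which gives the 12R alcohol cis to the ethyl group.

Step 9
Reactants: 12 oxocenol
Product: 13 (2R,3S,5Z,8R)-3-bromo-8-[(4S)-2,2-dimethyl-1,3-dioxolan-4-yl]-2-ethyl-3,4,7,8-tetrahydro-2H-oxocine
Conditions: CBr4, P(n-C8H17)3, toluene, 70 °C
Reagents that add atoms: carbon tetrabromide, BrC(Br)(Br)Br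
Why: Appel-type activation as the alkoxyphosphonium salt and SN2 displacement by bromide invert C12 to the 12S bromide trans to ethyl, the nucleophilic trialkylphosphine being suited to hindered medium-ring carbinols.

Step 10
Reactants: 13 bromo acetonide
Product: 14 (1S)-1-[(2R,4Z,7S,8R)-7-bromo-8-ethyl-3,6,7,8-tetrahydro-2H-oxocin-2-yl]ethane-1,2-diol
Conditions: AcOH/H2O 4:1, 40 °C
Reagents that add atoms: none
Why: Aqueous acid hydrolyses the terminal isopropylidene acetal while the secondary bromide, the ring ether and the alkene are inert under these mild conditions.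

Step 11
Reactants: 14 diol
Product: 16 (2S)-2-[(2R,4Z,7S,8R)-7-bromo-8-ethyl-3,6,7,8-tetrahydro-2H-oxocin-2-yl]-2-(methylsulfonyloxy)ethyl benzoate, via primary monobenzoate 15 (not isolated)
Conditions: BzCl (1.05 equiv), pyridine, CH2Cl2, −30 °C; then MsCl, 0 °C to rt
Reagents that add atoms: benzoyl chloride, O=C(Cl)c1ccccc1; methanesulfonyl chloride, CS(=O)(=O)Cl
Why: The primary C5 hydroxyl is acylated much faster than the hindered secondary C6 hydroxyl at low temperature, so that the following mesylation in the same flask activates C6 only, with retention at this stage.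

Step 12
Reactants: 16 benzoate mesylate
Product: 18 (2R,3S,5Z,8R)-3-bromo-2-ethyl-8-[(2R)-oxiran-2-yl]-3,4,7,8-tetrahydro-2H-oxocine, via hydroxy mesylate 17 (not isolated)
Conditions: K2CO3, MeOH, 0 °C to rt
Reagents that add atoms: none
Why: Methanolysis of the benzoate frees the C5 alkoxide, which displaces the neighbouring C6 mesylate in a 3-exo-tet Williamson closure with clean inversion and thereby turns 6S into the 6R configuration of the target.

Step 13
Reactants: 19 3-(trimethylsilyl)prop-2-ynal
Product: 20 (E)-(4-iodobut-3-en-1-yn-1-yl)trimethylsilane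
Conditions: CHI3, CrCl2, THF, 0 °C
Reagents that add atoms: iodoform, IC(I)I
Why: Takai olefination through the geminal dichromium reagent converts the aldehyde into the vinyl iodide with the E geometry that this reaction favours.

Step 14
Reactants: 18 epoxide; 20 vinyl iodide
Product: 23 (1R,3E)-1-[(2R,4Z,7S,8R)-7-bromo-8-ethyl-3,6,7,8-tetrahydro-2H-oxocin-2-yl]hex-3-en-5-yn-1-ol (deacetyl compound), via enynyllithium 21 (not isolated), via silylated enynol 22 (not isolated)
Conditions: 20, t-BuLi (just under 2 equiv per 20), Et2O, −78 °C; BF3·OEt2, then 18, −78 °C; then MeOH, K2CO3, rt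
Reagents that add atoms: none
Why: Iodine–lithium exchange proceeds with retention of the E geometry, the BF3-activated terminal epoxide is opened at the unhindered C5 at −78 °C faster than the vinylic organolithium can attack the hindered secondary bromide (no alkyllithium remains because the iodide is kept in slight excess), C6 is not touched, and carbonate-catalysed methanolysis then removes the alkynyl silane.

Step 15
Reactants: 23 deacetyl compound
Product: 24 (1R,3E)-1-[(2R,4Z,7S,8R)-7-bromo-8-ethyl-3,6,7,8-tetrahydro-2H-oxocin-2-yl]hex-3-en-5-yn-1-yl acetate (target)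
Conditions: Ac2O, pyridine, DMAP (cat), CH2Cl2, rt
Reagents that add atoms: acetic anhydride, CC(=O)OC(C)=O
Why: Standard DMAP-catalysed acylation of the only hydroxyl group gives the C6 acetate with retention.

Compound list
1 | hex-3-yn-2-one | CCC#CC(C)=O | starting material
2 | (4S)-2,2-dimethyl-1,3-dioxolane-4-carbaldehyde, (S)-glyceraldehyde acetonide | CC1(C)OC[C@H](O1)C=O | starting material
3 | lithium hex-1-en-3-yn-2-olate (lithium enolate of 1) | [Li]OC(=C)C#CCC | intermediate
4 | (1R)-1-[(4S)-2,2-dimethyl-1,3-dioxolan-4-yl]-1-hydroxyhept-4-yn-3-one | CC1(C)OC[C@H](O1)[C@H](O)CC(=O)C#CCC | intermediate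
5 | (2R)-2-[(4S)-2,2-dimethyl-1,3-dioxolan-4-yl]-6-ethyl-2,3-dihydro-4H-pyran-4-one | CC1(C)OC[C@H](O1)[C@H]2CC(=O)C=C(CC)O2 | intermediate
6 | 1,1-diethoxyethene | C=C(OCC)OCC | starting material
7 | (1R,3R,6R)-3-[(4S)-2,2-dimethyl-1,3-dioxolan-4-yl]-8,8-diethoxy-1-ethyl-2-oxabicyclo[4.2.0]octan-5-one | CC1(C)OC[C@H](O1)[C@H]2CC(=O)[C@@H]3CC(OCC)(OCC)[C@]3(CC)O2 | intermediate
8 | (1R,3R,5S,6S)-3-[(4S)-2,2-dimethyl-1,3-dioxolan-4-yl]-8,8-diethoxy-1-ethyl-2-oxabicyclo[4.2.0]octan-5-ol | CC1(C)OC[C@H](O1)[C@H]2C[C@H](O)[C@@H]3CC(OCC)(OCC)[C@]3(CC)O2 | intermediate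
9 | O-(bicyclooctan-5-yl) 1H-imidazole-1-carbothioate of 8 | CC1(C)OC[C@H](O1)[C@H]2C[C@H](OC(=S)n4ccnc4)[C@@H]3CC(OCC)(OCC)[C@]3(CC)O2 | intermediate
10 | (2R,5Z,8R)-8-[(4S)-2,2-dimethyl-1,3-dioxolan-4-yl]-3,3-diethoxy-2-ethyl-3,4,7,8-tetrahydro-2H-oxocine | CC1(C)OC[C@H](O1)[C@H]2C/C=C\CC(OCC)(OCC)[C@@H](CC)O2 | intermediate
11 | (2R,5Z,8R)-8-[(4S)-2,2-dimethyl-1,3-dioxolan-4-yl]-2-ethyl-7,8-dihydro-2H-oxocin-3(4H)-one | CC1(C)OC[C@H](O1)[C@H]2C/C=C\CC(=O)[C@@H](CC)O2 | intermediate
12 | (2R,3R,5Z,8R)-8-[(4S)-2,2-dimethyl-1,3-dioxolan-4-yl]-2-ethyl-3,4,7,8-tetrahydro-2H-oxocin-3-ol | CC1(C)OC[C@H](O1)[C@H]2C/C=C\C[C@@H](O)[C@@H](CC)O2 | intermediate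
13 | (2R,3S,5Z,8R)-3-bromo-8-[(4S)-2,2-dimethyl-1,3-dioxolan-4-yl]-2-ethyl-3,4,7,8-tetrahydro-2H-oxocine | CC1(C)OC[C@H](O1)[C@H]2C/C=C\C[C@H](Br)[C@@H](CC)O2 | intermediate
14 | (1S)-1-[(2R,4Z,7S,8R)-7-bromo-8-ethyl-3,6,7,8-tetrahydro-2H-oxocin-2-yl]ethane-1,2-diol | OC[C@H](O)[C@H]1C/C=C\C[C@H](Br)[C@@H](CC)O1 | intermediate
15 | (2S)-2-[(2R,4Z,7S,8R)-7-bromo-8-ethyl-3,6,7,8-tetrahydro-2H-oxocin-2-yl]-2-hydroxyethyl benzoate | O=C(OC[C@H](O)[C@H]1C/C=C\C[C@H](Br)[C@@H](CC)O1)c2ccccc2 | intermediate
16 | (2S)-2-[(2R,4Z,7S,8R)-7-bromo-8-ethyl-3,6,7,8-tetrahydro-2H-oxocin-2-yl]-2-(methylsulfonyloxy)ethyl benzoate | O=C(OC[C@H](OS(C)(=O)=O)[C@H]1C/C=C\C[C@H](Br)[C@@H](CC)O1)c2ccccc2 | intermediate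
17 | (1S)-1-[(2R,4Z,7S,8R)-7-bromo-8-ethyl-3,6,7,8-tetrahydro-2H-oxocin-2-yl]-2-hydroxyethyl methanesulfonate | OC[C@H](OS(C)(=O)=O)[C@H]1C/C=C\C[C@H](Br)[C@@H](CC)O1 | intermediate
18 | (2R,3S,5Z,8R)-3-bromo-2-ethyl-8-[(2R)-oxiran-2-yl]-3,4,7,8-tetrahydro-2H-oxocine | C1O[C@H]1[C@H]2C/C=C\C[C@H](Br)[C@@H](CC)O2 | intermediate
19 | 3-(trimethylsilyl)prop-2-ynal | C[Si](C)(C)C#CC=O | starting material
20 | (E)-(4-iodobut-3-en-1-yn-1-yl)trimethylsilane | C[Si](C)(C)C#C/C=C/I | intermediate
21 | (E)-[4-(trimethylsilyl)but-1-en-3-yn-1-yl]lithium | C[Si](C)(C)C#C/C=C/[Li] | intermediate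
22 | (1R,3E)-1-[(2R,4Z,7S,8R)-7-bromo-8-ethyl-3,6,7,8-tetrahydro-2H-oxocin-2-yl]-6-(trimethylsilyl)hex-3-en-5-yn-1-ol | C[Si](C)(C)C#C/C=C/C[C@@H](O)[C@H]1C/C=C\C[C@H](Br)[C@@H](CC)O1 | intermediate
23 | (1R,3E)-1-[(2R,4Z,7S,8R)-7-bromo-8-ethyl-3,6,7,8-tetrahydro-2H-oxocin-2-yl]hex-3-en-5-yn-1-ol | C#C/C=C/C[C@@H](O)[C@H]1C/C=C\C[C@H](Br)[C@@H](CC)O1 | intermediate
24 | (1R,3E)-1-[(2R,4Z,7S,8R)-7-bromo-8-ethyl-3,6,7,8-tetrahydro-2H-oxocin-2-yl]hex-3-en-5-yn-1-yl acetate | C#C/C=C/C[C@@H](OC(C)=O)[C@H]1C/C=C\C[C@H](Br)[C@@H](CC)O1 | target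

Total steps: 15. Longest linear sequence: 14 steps (steps 1–12, 14 and 15); step 13 is a one-step branch.

Steps most likely to fail

**Step 3.**
- What may go wrong: the congested 1,4-biradical may revert instead of closing a bond between two fully substituted carbons. The electron-rich alkene may add to the carbonyl group. The ketene acetal may oligomerise on traces of acid.
- Fallback, from 5 back to 11: the smaller and more robust vinyl acetate is used as the two-carbon partner. C12 then arrives at the alcohol level as an epimer mixture that is levelled by oxidation.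
- Irradiation of 5 in vinyl acetate should give the 8-acetoxy photoadduct F1, and NaBH4 in MeOH the alcohol F2.
- Thiocarbonyldiimidazole gives the imidazolylthiocarbonate F3, and Bu3SnH/AIBN the ring-expanded oxocenyl acetate F4.
- K2CO3 in MeOH gives the oxocenol F5 (both C12 epimers). Dess–Martin periodinane oxidises both epimers to ketone 11.

**Step 6.**
- What may go wrong: the outer C10–C11 bond may be cleaved for stereoelectronic reasons, or hydrogen may be transferred to the C9 radical too early. The C13 radical may add across the ring to the new alkene, or the facial selectivity of the final hydrogen transfer may be poor.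
- Fallback, from 8 back to 10: a polar instead of a radical ring opening.
- Alcohol 8 (hydroxyl cis to the cyclobutane, as drawn) is converted into the C9 triflate F6 (Tf2O, 2,6-di-tert-butyl-4-methylpyridine, CH2Cl2, −78 °C). F6 is warmed without isolation in the presence of Bu3SnH as hydride donor.
- The equatorial C9–O bond is antiperiplanar to C10–C13 but not to C10–C11. A Grob-type (retro-Prins) heterolysis, pushed by the ring-oxygen lone pair and by the cyclobutane strain, can therefore open only the shared bond.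
- The eight-membered oxocarbenium ion is reduced at C13. The tin triflate that forms is too weak a Lewis acid to ionise the ketals at low temperature.
- The closest known reaction is the Lewis-acid ring expansion of cyclopropane-fused glycals that carry a leaving group next to the small ring, with silane trapping.

**Step 14.**
- What may go wrong: the organolithium may attack the secondary bromide (elimination or exchange). The Lewis acid may rearrange the epoxide. The enynyllithium may decay before it reacts.
- Fallback, from 18 back to 23: the side chain is built in stages with milder reagents.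
- Opening of 18 with vinylmagnesium bromide and CuI (10 mol %) in THF at −40 °C should give the homoallylic alcohol F7.
- Cross metathesis with crotonaldehyde (second-generation Hoveyda–Grubbs catalyst, CH2Cl2, 40 °C) gives the (E)-enal F8.
- Colvin rearrangement with lithiated trimethylsilyldiazomethane (excess, THF, −78 °C to 0 °C) turns the aldehyde into the terminal alkyne of 23.

Further compounds
F1 | step 3 | 8-acetoxy analogue of 7: 3-[(4S)-2,2-dimethyl-1,3-dioxolan-4-yl]-1-ethyl-5-oxo-2-oxabicyclo[4.2.0]octan-8-yl acetate (both C12 epimers) | CC1(C)OC[C@H](O1)[C@H]2CC(=O)[C@@H]3CC(OC(C)=O)[C@]3(CC)O2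
F2 | step 3 | 5-hydroxy compound from F1 | CC1(C)OC[C@H](O1)[C@H]2C[C@H](O)[C@@H]3CC(OC(C)=O)[C@]3(CC)O2
F3 | step 3 | 1H-imidazole-1-carbothioate of F2 | CC1(C)OC[C@H](O1)[C@H]2C[C@H](OC(=S)n4ccnc4)[C@@H]3CC(OC(C)=O)[C@]3(CC)O2
F4 | step 3 | (2R,5Z,8R)-8-[(4S)-2,2-dimethyl-1,3-dioxolan-4-yl]-2-ethyl-3,4,7,8-tetrahydro-2H-oxocin-3-yl acetate (both C12 epimers) | CC1(C)OC[C@H](O1)[C@H]2C/C=C\CC(OC(C)=O)[C@@H](CC)O2
F5 | step 3 | (2R,5Z,8R)-8-[(4S)-2,2-dimethyl-1,3-dioxolan-4-yl]-2-ethyl-3,4,7,8-tetrahydro-2H-oxocin-3-ol (both C12 epimers) | CC1(C)OC[C@H](O1)[C@H]2C/C=C\CC(O)[C@@H](CC)O2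
F6 | step 6 | trifluoromethanesulfonate of 8 | CC1(C)OC[C@H](O1)[C@H]2C[C@H](OS(=O)(=O)C(F)(F)F)[C@@H]3CC(OCC)(OCC)[C@]3(CC)O2
F7 | step 14 | (1R)-1-[(2R,4Z,7S,8R)-7-bromo-8-ethyl-3,6,7,8-tetrahydro-2H-oxocin-2-yl]but-3-en-1-ol | C=CC[C@@H](O)[C@H]1C/C=C\C[C@H](Br)[C@@H](CC)O1
F8 | step 14 | (2E,5R)-5-[(2R,4Z,7S,8R)-7-bromo-8-ethyl-3,6,7,8-tetrahydro-2H-oxocin-2-yl]-5-hydroxypent-2-enal | O=C/C=C/C[C@@H](O)[C@H]1C/C=C\C[C@H](Br)[C@@H](CC)O1
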